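Assumption: 1 and 2 are taken as catalogue compounds. Positions in every intermediate are called by the numbering of 11: C1 carbonyl carbon, C2=C3 alkene, C4 acetoxy carbon, C5 ring carbinol carbon, C1′ side-chain carbinol carbon.

## Structural features

The target 11 is a cyclopent-2-enone whose C5 is a fully substituted carbinol carbon carrying a 1-hydroxypentadecyl chain; the only other ring substituent is an acetoxy group at C4. Three stereocentres stand in a row, C4 (R), C5 (S) and C1′ (S). The C4 acetate is trans to the C5 hydroxyl and therefore cis to the side chain, and the C5 and C1′ oxygens are erythro. The molecule is at once a γ-acyloxy enone, a tertiary α-ketol and an aldol (the C1′ hydroxyl is β to the C1 carbonyl). Base therefore invites retro-aldol cleavage of the C5–C1′ bond, loss of the ester, and migration of the acetyl group from O4 to the cis-disposed O1′ through a six-membered transition state. The carbon skeleton is simple, one ring and one ring-to-chain bond. The real difficulty is to place a single acetate on one of three neighbouring oxygens while fixing three contiguous centres, one of them quaternary. A trans C4/C5 dioxygen pair next to a carbinol at C1′ is what remains when an oxirane across C4–C5, built on the alkene of an allylic alcohol, is opened at C4 by a carboxylate. The C1′ hydroxyl can thus serve twice, to direct and resolve the epoxidation and to anchor titanium for the opening.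

## Logic of the disconnections

11 to 9 (through 10): the C2=C3 π bond is removed and the C1 oxygen and both hydroxyls are capped with silicon. The enone is the most base-sensitive and electrophilic part, so it is introduced last. Because C5 has no hydrogen, enolisation of C1 can go only toward C2, so the regiochemistry of the dehydrogenation is automatic. The demand on the forward step is that oxidation by palladium must not ionise the acetate, which becomes allylic as the enone forms, and that the final desilylation must be mildly acidic.

9 to 8: three O–Si bonds are cut. Capping the two hydroxyls in the same operation that makes the silyl enol ether avoids separate protection steps. The forward step must enolise the ketone without a strong base, which would attack the acetate or trigger retro-aldol cleavage.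

8 to 7: the C1 carbonyl is traced back to its dioxolane. The ketone must stay masked during the organolithium addition, the epoxidation and the titanium-mediated opening, where a free C1 carbonyl would make C5 part of an α-keto oxirane and an aldol at the same time. The forward hydrolysis must be mild enough to leave the acetate on O4.

7 to 5 and 6: the C4–O(acetyl) bond is cut. This is the strategic cut because it derives the position of the acetate and the C4 configuration from one strained precursor. All three oxygens of 7 are already differentiated without any protecting group on a hydroxyl. The C1′ hydroxyl of 5 is deliberately left free, since it is the handle for titanium. The forward step must attack C4 and not C5, with clean inversion.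

5 to 4: the two C–O bonds of the oxirane are cut. A titanium–tartrate epoxidation of the allylic alcohol sets C4 and C5 and at the same time selects the (1′S)-enantiomer from the racemate. The gain is two stereocentres and the resolution in one operation. The demand is a large rate difference between the enantiomers, a reaction stopped below half conversion, and erythro selectivity.

4 to 1 and 2 (through 3): the C5–C1′ bond is cut. This joins the ring and the chain from two catalogue compounds in one step. The forward step needs a clean bromine–lithium exchange and addition to the aldehyde without enolising it; the C1′ centre may form without control.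

## Other disconnections considered

Alternative 1: The cut is the C1–C5 ring bond, leading back to keto aldehyde A1, a 2,2-dimethyl-1,3-dioxan-5-one whose ketone carbon is the future C5. One α-carbon of A1 carries the tetradecyl group (future C1′) and the other (future C4) a 3-oxopropyl arm ending in the future C1. In the forward step a chiral triazolylidene carbene would turn the aldehyde into an acyl anion equivalent that adds to the ketone in an intramolecular crossed benzoin reaction, giving the cis-fused acyloin A2. Both α-oxy centres of A1 can epimerise under the basic conditions, so the catalyst could funnel the stereoisomer mixture into one product.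
- In its favour: a catalytic C–C bond formation closes the ring, creates the quaternary C5 carbinol and could set all three stereocentres at once. No material is discarded, which is better than the kinetic resolution of the chosen plan. The acetonide bridge enforces the cis relation between the C4 oxygen and the side chain that 11 needs.
- Against it: once the acetonide of A2 is removed, the C4 and C1′ hydroxyls are both free secondary alcohols, and acetylating only C4 becomes a selectivity problem that the chosen plan never meets. The catalyst would have to choose among four stereoisomers of A1 whose epimerisation must outpace cyclisation, and β-elimination of a ring oxygen from the enolisable dioxanone competes. A1 itself needs several steps.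
- Comparison: on structure the two plans are equal in one respect, since A2 is also a 2,3-dihydro compound and needs the same late dehydrogenation. On mechanism the chosen plan relies on stereospecific C–O events (directed epoxidation, SN2 inversion) that are easier to predict than a dynamic catalyst-controlled C–C addition. On step economy Alternative 1 is longer: deprotection, selective acetylation and dehydrogenation after A2, plus the preparation of A1.

Alternative 2: The cut is the C4–H bond, leading back to the spiro ene-dione A3, in which C5 carries two equivalent carbonyl arms and the C5/C1′ diol is tied as an acetonide with C1′ already (S). In the forward step an NADPH-dependent ketoreductase would reduce one of the two diastereotopic carbonyls from one face, creating C4 and C5 together and giving hydroxy enone A4.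
- In its favour: the enone is already in place, so no dehydrogenation is needed. A4 has a single free hydroxyl, so acetylation is unambiguous. On both points this alternative is better than the chosen plan. The reduction would run under mild aqueous conditions, and only two steps (acetylation, acetonide cleavage) would separate A4 from 11, against three after the key step of the chosen plan.
- Against it: A3 is a 2,2-dioxygenated cyclopent-4-ene-1,3-dione, strongly electrophilic and liable in buffer to hydration, ring opening and conjugate addition. A suitable enzyme would have to be found by screening, with four possible alcohols (two carbonyls, two faces) and possible reduction of the alkene. A3 needs its own multi-step preparation with C1′ set separately. The final acidic acetonide cleavage exposes the same migration-prone acetate/diol array as the chosen endgame.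
- Comparison: on structure Alternative 2 is the better at the end of the route. On mechanism it depends on reagent control for which no predictive model exists for this substrate, whereas the chosen plan uses well-understood directing effects. On overall step economy the short endgame is offset by the longer way to A3.

Alternative 3: The cut is the C4–C5 ring bond. Furyl carbinol A5, carrying the (S)-configured silyloxy centre that becomes C1′, would be ring-expanded by an Achmatowicz oxidation to the 6-hydroxypyranone A6. In the forward key step triethylamine would open A6 to its cis-4-oxo-enal, enolise it to the enediolate, and the C5 carbon would add to the aldehyde carbon C4 in an intramolecular aldol reaction to give cyclopentenone A7.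
- In its favour: the route is very short and starts from a furan. The enone is present from the start, and the ring stereocentres of A6 need no control because they are erased. With C1′ silylated, the only acylable secondary hydroxyl of A7 is at C4. On step count, on avoiding a palladium dehydrogenation and on avoiding a resolution this alternative is better than the chosen plan.
- Against it: the required erythro relation between C5 and C1′ would rest on the facial bias that the neighbouring silyloxy centre exerts on the enediolate, for which there is no firm model. The reversible aldol could equilibrate the isomers but not necessarily toward the one needed. Base could move the silyl group from O1′ to the C5 oxygen or isomerise the 4-hydroxy enone further. A5 must be made with C1′ enantiopure next to an epimerisable position.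
- Comparison: on structure both plans end with the same unprotected array. On mechanism the chosen plan fixes C4, C5 and C1′ by stereospecific steps, whereas Alternative 3 leaves two of them to substrate or thermodynamic control. On step economy Alternative 3 is shorter.

Key step: step 3

## Route

Step 1
Reactants: 1 6-bromo-1,4-dioxaspiro[4.4]non-6-ene; 2 pentadecanal
Product: 4 rac-1-(1,4-dioxaspiro[4.4]non-6-en-6-yl)pentadecan-1-ol, via 1,4-dioxaspiro[4.4]non-6-en-6-yllithium 3 (not isolated)
Conditions: n-BuLi (1.05 equiv), THF, −78 °C; then 2, −78 → 0 °C; aq. NH4Cl
Reagents that add atoms: none
Why: Bromine–lithium exchange followed by 1,2-addition of the alkenyllithium to the aldehyde; the ketal is inert to the organolithium, and the C1′ centre forms without control, which is acceptable because step 2 resolves it.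

Step 2
Reactants: 4 rac-1-(1,4-dioxaspiro[4.4]non-6-en-6-yl)pentadecan-1-ol
Product: 5 (6S,7S)-6,7-epoxy-6-[(1S)-1-hydroxypentadecyl]-1,4-dioxaspiro[4.4]nonane (erythro epoxy alcohol)
Conditions: Ti(OiPr)4 (0.1 equiv), L-(+)-diisopropyl tartrate (0.15 equiv), t-BuOOH (0.45 equiv, anhydrous in decane), 4 Å molecular sieves, CH2Cl2, −20 °C; chromatographic separation from unreacted alcohol
Reagents that add atoms: tert-butyl hydroperoxide, CC(C)(C)OO
Why: Sharpless kinetic-resolution epoxidation: on the titanium–L-(+)-tartrate template the (1′S)-enantiomer of 4 is the fast-reacting one (tetradecyl chain pointing away from the catalyst) and receives oxygen on the alkene face that makes the C5–O and C1′–O bonds erythro, a preference reinforced by allylic 1,2-strain with the ketal carbon geminal to the carbinol, so C4 and C5 are set by the catalyst and C1′ by the resolution. Sub-stoichiometric oxidant keeps the slow (1′R)-enantiomer from reacting, and catalytic titanium with sieves limits opening of the sensitive trisubstituted oxirane.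

Step 3
Reactants: 5 (6S,7S)-6,7-epoxy-6-[(1S)-1-hydroxypentadecyl]-1,4-dioxaspiro[4.4]nonane; 6 acetic acid
Product: 7 (6S,7R)-6-hydroxy-6-[(1S)-1-hydroxypentadecyl]-1,4-dioxaspiro[4.4]nonan-7-yl acetate
Conditions: Ti(OiPr)4 (1.5 equiv), 6 (3 equiv), CH2Cl2, 0 °C → rt; aq. potassium sodium tartrate work-up
Reagents that add atoms: none
Why: Ligand exchange places the C1′ alkoxide of 5 on titanium, which then also binds the oxirane oxygen in a five-membered chelate and weakens the C4–O bond. Acetate from 6 attacks C4 from the face opposite the oxirane oxygen in an SN2 opening driven by release of three-ring strain, so the acetoxy group ends trans to the new tertiary hydroxyl at C5 and cis to the side chain. The closest known reaction type is the Ti(OiPr)4-mediated opening of 2,3-epoxy alcohols by carboxylic acids at the carbon remote from the carbinol. No ring is closed; the oxirane is opened and the carbon skeleton is unchanged. The one new stereocentre, C4, is controlled by inversion at a carbon whose configuration was fixed in step 2, while C5 and C1′ keep their configuration because their C–O bonds are not broken. The step needs attack at C4 and not at C5: chelation through the C1′ oxygen activates the distal C–O bond, and C5 is fully substituted and flanked by the electron-poor ketal carbon, which disfavours both SN2 and cation-like attack there. Transfer of isopropoxide and titanium-catalysed acyl transfer are kept down by the excess of 6, the low temperature, a short reaction time and the neutral tartrate work-up.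

Step 4
Reactants: 7 (6S,7R)-6-hydroxy-6-[(1S)-1-hydroxypentadecyl]-1,4-dioxaspiro[4.4]nonan-7-yl acetate
Product: 8 (1R,2S)-2-hydroxy-2-[(1S)-1-hydroxypentadecyl]-3-oxocyclopentyl acetate
Conditions: pyridinium p-toluenesulfonate (0.3 equiv), acetone–H2O (9:1), 55 °C
Reagents that add atoms: water, O
Why: Acid-catalysed hydrolysis (transketalisation to acetone) of the dioxolane under buffered conditions that leave a secondary acetate alone; no stereocentre is enolisable, since C5 is quaternary and C4 is not α to the carbonyl.

Step 5
Reactants: 8 (1R,2S)-2-hydroxy-2-[(1S)-1-hydroxypentadecyl]-3-oxocyclopentyl acetate
Product: 9 tris(trimethylsilyl) derivative of 8: C1 trimethylsilyl enol ether (C1=C2) with trimethylsilyl ethers at O5 and O1′, C4 acetate retained, configuration at C4, C5 and C1′ as in 8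
Conditions: TMSOTf (3.6 equiv), Et3N (6 equiv), CH2Cl2, −20 → 0 °C; pentane, cold aq. NaHCO3 wash; used crude
Reagents that add atoms: trimethylsilyl trifluoromethanesulfonate, C[Si](C)(C)OS(=O)(=O)C(F)(F)F
Why: Soft enolisation with a silyl triflate and a tertiary amine silylates both hydroxyls and converts the ketone into its silyl enol ether; only C2 carries α-hydrogens, so one regioisomer is possible, ester enolisation is far slower, and no strong base is present that could cause retro-aldol cleavage.

Step 6
Reactants: 9 tris(trimethylsilyl) derivative of 8
Product: 11 (1R,5S)-5-hydroxy-5-[(1S)-1-hydroxypentadecyl]-4-oxocyclopent-2-en-1-yl acetate (target), via enone bis(trimethylsilyl) ether 10 (not isolated)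
Conditions: Pd(OAc)2 (1.1 equiv), MeCN, rt; filtration through Celite; then citric acid, MeOH, 0 °C → rt
Reagents that add atoms: none
Why: Saegusa–Ito oxidation: the silyl enol ether transfers to divalent palladium to give a C2-bound palladium enolate, β-hydride elimination from C3 gives the C2=C3 enone, and zerovalent palladium precipitates without phosphine ligands that would help it ionise the allylic acetate. Methanolic citric acid then cleaves the two trimethylsilyl ethers without touching the acetate; no stereocentre is formed or disturbed.

## Compound list

1 | 6-bromo-1,4-dioxaspiro[4.4]non-6-ene | BrC1=CCCC12OCCO2 | starting material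
2 | pentadecanal | CCCCCCCCCCCCCCC=O | starting material
3 | 1,4-dioxaspiro[4.4]non-6-en-6-yllithium | [Li]C1=CCCC12OCCO2 | intermediate (not isolated)
4 | rac-1-(1,4-dioxaspiro[4.4]non-6-en-6-yl)pentadecan-1-ol (racemic at C1′) | CCCCCCCCCCCCCCC(O)C1=CCCC12OCCO2 | intermediate
5 | (6S,7S)-6,7-epoxy-6-[(1S)-1-hydroxypentadecyl]-1,4-dioxaspiro[4.4]nonane (erythro) | CCCCCCCCCCCCCC[C@H](O)[C@@]1(O3)C2(OCCO2)CC[C@@H]13 | intermediate
6 | acetic acid | CC(=O)O | starting material
7 | (6S,7R)-6-hydroxy-6-[(1S)-1-hydroxypentadecyl]-1,4-dioxaspiro[4.4]nonan-7-yl acetate | CCCCCCCCCCCCCC[C@H](O)[C@@]1(O)C2(OCCO2)CC[C@H]1OC(C)=O | intermediate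
8 | (1R,2S)-2-hydroxy-2-[(1S)-1-hydroxypentadecyl]-3-oxocyclopentyl acetate | CCCCCCCCCCCCCC[C@H](O)[C@@]1(O)C(=O)CC[C@H]1OC(C)=O | intermediate
9 | tris(trimethylsilyl) derivative of 8 (C1 silyl enol ether, O5 and O1′ silyl ethers) | CCCCCCCCCCCCCC[C@H](O[Si](C)(C)C)[C@@]1(O[Si](C)(C)C)C(O[Si](C)(C)C)=CC[C@H]1OC(C)=O | intermediate
10 | bis(trimethylsilyl) ether of 11 (O5 and O1′) | CCCCCCCCCCCCCC[C@H](O[Si](C)(C)C)[C@@]1(O[Si](C)(C)C)C(=O)C=C[C@H]1OC(C)=O | intermediate (not isolated)
11 | (1R,5S)-5-hydroxy-5-[(1S)-1-hydroxypentadecyl]-4-oxocyclopent-2-en-1-yl acetate | CCCCCCCCCCCCCC[C@H](O)[C@@]1(O)C(=O)C=C[C@H]1OC(C)=O | target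

## Step count and risks

Total step count: 6. Longest linear sequence: 6 steps, from 1 to 11; 2 and 6 enter in steps 1 and 3.

Least certain steps:

Step 3 (key step). Most likely to go wrong: competing transfer of isopropoxide from titanium to C4, and titanium-catalysed acyl transfer that moves the new acetyl group from O4 to the cis-disposed O1′ or passes it to isopropanol. Attack at C4 may also be slowed by the adjacent quaternary centre, which lengthens the exposure. Fallback, from 5 back to 8: the oxirane is opened hydrolytically and the acetate is placed by protecting-group control. NaOH in aqueous DMSO at about 70 °C should open 5 at C4 with inversion, Payne isomerisation being blocked because it would need attack at the quaternary C5, to give the 4,5-trans triol ketal F1. 2,2-Dimethoxypropane with pyridinium p-toluenesulfonate should tie the C5 and C1′ hydroxyls as the five-membered acetonide F2, since the trans C4 hydroxyl cannot share a five-membered ring with O5. Acetic anhydride, pyridine and DMAP then acetylate the one remaining hydroxyl to give the acetonide acetate F3. Aqueous acetic acid in THF removes the acetonide and the dioxolane together and returns to the route at 8.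

Step 2. Most likely to go wrong: an insufficient rate difference between the enantiomers or erosion of the erythro preference, because the bulky ketal carbon sits geminal to the carbinol and the ketal oxygens can compete for titanium. The oxirane may also be opened by isopropoxide or tartrate during the reaction. Half of 4 is lost by design. Fallback, from 4 back to 5: the enantioselectivity is moved from resolution to ketone reduction. MnO2 in CH2Cl2 oxidises 4 to the enone F4. Corey–Bakshi–Shibata reduction with (R)-2-methyl-oxazaborolidine and BH3·SMe2 at −30 °C, the alkenyl group acting as the large substituent, should give the (1S)-allylic alcohol F5. A matched Sharpless epoxidation (Ti(OiPr)4, L-(+)-diisopropyl tartrate, t-BuOOH, 4 Å sieves, −20 °C) run to full conversion then gives 5. The (1′R)-alcohol left over from step 2 can enter the same sequence.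

Step 4. Most likely to go wrong: slow hydrolysis of a dioxolane that stands next to an oxygenated quaternary carbon, and, under the longer acid exposure this invites, acid-catalysed acyl migration from O4 to O1′. Fallback, from 7 back to 9: the ketal is cleaved without aqueous acid and with both hydroxyls masked. TMSOTf and 2,2′-bipyridyl in CH2Cl2 at 0 °C silylate the two hydroxyls and open the dioxolane to a pyridinium adduct that water hydrolyses at neutral pH, giving the bis(trimethylsilyl) ether of 8, F6. TMSOTf and Et3N then convert F6 into 9.

Step 6. Most likely to go wrong: ionisation of the newly allylic C4 acetate by the zerovalent palladium that the oxidation produces, and incomplete oxidation, which returns 8 after desilylation. Fallback, from 9 back to 10: the dehydrogenation is done through selenium instead of palladium. PhSeCl in CH2Cl2 at −78 °C converts 9 into the 2-phenylselanyl ketone F7. H2O2 with pyridine at 0 °C oxidises it to the selenoxide, whose syn-elimination can only take a hydrogen from C3 and so gives 10. The citric acid/methanol treatment of step 6 then releases 11.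

## Further compounds

F1 | step 3 | (6S,7R)-6-[(1S)-1-hydroxypentadecyl]-1,4-dioxaspiro[4.4]nonane-6,7-diol | CCCCCCCCCCCCCC[C@H](O)[C@@]1(O)C2(OCCO2)CC[C@H]1O
F2 | step 3 | O5,O1′-isopropylidene derivative of F1 (spiro dioxolane, free C4 hydroxyl) | CCCCCCCCCCCCCC[C@H](O3)[C@@]1(OC3(C)C)C2(OCCO2)CC[C@H]1O
F3 | step 3 | C4 acetate of F2 | CCCCCCCCCCCCCC[C@H](O3)[C@@]1(OC3(C)C)C2(OCCO2)CC[C@H]1OC(C)=O
F4 | step 2 | 1-(1,4-dioxaspiro[4.4]non-6-en-6-yl)pentadecan-1-one | CCCCCCCCCCCCCCC(=O)C1=CCCC12OCCO2
F5 | step 2 | (1S)-1-(1,4-dioxaspiro[4.4]non-6-en-6-yl)pentadecan-1-ol | CCCCCCCCCCCCCC[C@H](O)C1=CCCC12OCCO2
F6 | step 4 | bis(trimethylsilyl) ether of 8 (O5 and O1′) | CCCCCCCCCCCCCC[C@H](O[Si](C)(C)C)[C@@]1(O[Si](C)(C)C)C(=O)CC[C@H]1OC(C)=O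
F7 | step 6 | 2-phenylselanyl derivative of F6 (both C2 epimers) | CCCCCCCCCCCCCC[C@H](O[Si](C)(C)C)[C@@]1(O[Si](C)(C)C)C(=O)C([Se]c2ccccc2)C[C@H]1OC(C)=O
A1 | alternative 1 | 3-(2,2-dimethyl-5-oxo-6-tetradecyl-1,3-dioxan-4-yl)propanal (stereolabile at both α-carbons) | CCCCCCCCCCCCCCC1OC(C)(C)OC(CCC=O)C1=O
A2 | alternative 1 | cis-fused 4a-hydroxy-2,2-dimethyl-4-tetradecyl-tetrahydrocyclopenta[d][1,3]dioxin-5-one (O4,O1′-isopropylidene derivative of 2,3-dihydro-4-deacetyl-11) | CCCCCCCCCCCCCC[C@H](O2)[C@@]1(O)C(=O)CC[C@H]1OC2(C)C
A3 | alternative 2 | (4S)-2,2-dimethyl-4-tetradecyl-1,3-dioxaspiro[4.4]non-7-ene-6,9-dione | CCCCCCCCCCCCCC[C@H](O2)C1(OC2(C)C)C(=O)C=CC1=O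
A4 | alternative 2 | 9-hydroxy-2,2-dimethyl-4-tetradecyl-1,3-dioxaspiro[4.4]non-7-en-6-one (O5,O1′-acetonide of 4-deacetyl-11) | CCCCCCCCCCCCCC[C@H](O2)[C@@]1(OC2(C)C)C(=O)C=C[C@H]1O
A5 | alternative 3 | (2S)-2-[tert-butyl(dimethyl)silyl]oxy-1-(furan-2-yl)hexadecan-1-ol (either C1 epimer) | CCCCCCCCCCCCCC[C@H](O[Si](C)(C)C(C)(C)C)C(O)c1ccco1
A6 | alternative 3 | 6-hydroxy-2-[(1S)-1-[tert-butyl(dimethyl)silyl]oxypentadecyl]-2H-pyran-3(6H)-one (mixture at C2 and C6) | CCCCCCCCCCCCCC[C@H](O[Si](C)(C)C(C)(C)C)C1OC(O)C=CC1=O
A7 | alternative 3 | O1′-tert-butyldimethylsilyl ether of 4-deacetyl-11 (4,5-trans diol) | CCCCCCCCCCCCCC[C@H](O[Si](C)(C)C(C)(C)C)[C@@]1(O)C(=O)C=C[C@H]1O
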